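**Retrosynthetic overview**
- Late stage: the O15 docosanoate comes from a Steglich esterification, and the C12–C13 bond from a B-alkyl Suzuki coupling of the C12 iodide 16 with the Z alkenyl iodide 21 (from but-2-yne-1,4-diol), which fixes the side-chain alkene geometry.
- The C17 methyl comes from the C8 ketone (methylenation, hydroxyl-directed hydrogenation); quaternary C9 and H10 come from Birch reductive alkylation of bicyclic enone 10; ring B (C9=C10 aldol) is formed second.
- Ring A is formed first, from the achiral diketone 4 and a vinylphosphonium salt: Michael addition (C1–C2), then intramolecular Wittig closure of C3=C4, with desymmetrization that sets C5. C10, C9 and C8 are all relayed from C5.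
- Enabling feature: the array C18–C4(–C5)–C10–C1 around quaternary C5 is a latent 3,3-disubstituted pentane-2,4-dione with two enantiotopic acetyls. C4 keeps its methyl and becomes the Wittig acceptor; C10 is carried as a ketone whose oxygen is lost in the later aldol condensation and Birch reduction.

Key step: step 3

Remark: positions use clerodane numbering (ring A = C1–C5, C10; ring B = C5–C10). The chiral amide is used as the antipode that deprotonates the pro-S acetyl of 4.

Step 1
Reactants: 1 3-methylpentane-2,4-dione; 2 pent-1-en-3-one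
Product: 3 3-acetyl-3-methyloctane-2,6-dione
Conditions: Et3N (0.1 equiv), MeCN, 23 °C
Reagents that add atoms: none
Why: Base-catalysed Michael addition of the tertiary β-diketone carbon to the vinyl ketone forms the C5–C6 bond and quaternary C5, which is not yet stereogenic because its two acetyl groups are identical.

Step 2
Reactants: 3 3-acetyl-3-methyloctane-2,6-dione
Product: 4 3-[2-(2-ethyl-1,3-dioxolan-2-yl)ethyl]-3-methylpentane-2,4-dione
Conditions: 1,2-bis(trimethylsilyloxy)ethane (1.1 equiv), TMSOTf (2 mol %), CH2Cl2, −78 °C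
Reagents that add atoms: 1,2-bis(trimethylsilyloxy)ethane C[Si](C)(C)OCCO[Si](C)(C)C
Why: Noyori dioxolanation under kinetic control should occur only at the unhindered ethyl ketone (C8), because both acetyl carbonyls are flanked by quaternary C5, and it removes the only competing enolizable ketone before the key step.

Step 3
Reactants: 4 3-[2-(2-ethyl-1,3-dioxolan-2-yl)ethyl]-3-methylpentane-2,4-dione; 5 vinyltriphenylphosphonium bromide
Product: 8 (S)-2-[2-(2-ethyl-1,3-dioxolan-2-yl)ethyl]-2,3-dimethylcyclohex-3-en-1-one, via lithium enolate 6 (not isolated), via phosphonium ylide 7 (not isolated)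
Conditions: C2-symmetric bis(1-phenylethyl)amine (enantiomer giving (S)-8), n-BuLi, LiCl, THF, −78 °C; then 5, −78 → 60 °C
Reagents that add atoms: none
Why: Proposed new method: the chiral lithium amide removes a proton from one of the two enantiotopic acetyl methyl groups of 4 (the only acidic C–H bonds, since the C8 ketone is masked), enolate 6 adds to the vinylphosphonium salt to give ylide 7, and 7 closes ring A by an intramolecular Wittig reaction on the other acetyl, which forms the C3=C4 bond. The closest known reaction types are the Schweizer annulation (enolate conjugate addition to vinyltriphenylphosphonium bromide followed by intramolecular Wittig olefination) and the enantiotopic deprotonation of prochiral ketones by chiral lithium amides; their combination on an acyclic gem-diacetyl compound is new. Ring A closes by 6-exo-trig attack of the ylide carbon C3 on the C4 carbonyl and collapse of the oxaphosphetane, and attack on the C10 carbonyl would need a four-membered ring, so the regiochemistry is fixed. The only stereocentre, quaternary C5, is set in the deprotonation, where the base is expected to tell the two acetyls apart through a lithium chelate that involves the dioxolane-bearing arm, which differs from the C19 methyl in its ability to coordinate lithium. The step needs enantiotopic-group selectivity and a configurationally stable enolate; LiCl, low temperature and immediate capture by the highly electrophilic phosphonium salt are meant to suppress proton exchange between the two acetyls.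

Step 4
Reactants: 8 (S)-2-[2-(2-ethyl-1,3-dioxolan-2-yl)ethyl]-2,3-dimethylcyclohex-3-en-1-one
Product: 10 (S)-1,4a,5-trimethyl-4,4a,7,8-tetrahydronaphthalen-2(3H)-one, via diketone 9 (not isolated)
Conditions: HCl (0.2 equiv), THF/H2O, 40 °C; then KOH, MeOH, 60 °C
Reagents that add atoms: none
Why: Acidic hydrolysis of the dioxolane and base-mediated intramolecular aldol condensation (Robinson-type closure of ring B, C9 onto the C10 carbonyl) should give the enone, with quaternary C5 untouched and the C3=C4 bond unable to move into conjugation.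

Step 5
Reactants: 10 (S)-1,4a,5-trimethyl-4,4a,7,8-tetrahydronaphthalen-2(3H)-one
Product: 12 ethyl 2-[(1R,4aR,8aS)-1,4a,5-trimethyl-2-oxo-1,2,3,4,4a,7,8,8a-octahydronaphthalen-1-yl]acetate, via lithium enolate 11 (not isolated)
Conditions: Li (2.2 equiv), NH3(l), THF, t-BuOH (1.0 equiv), −78 °C; evaporate NH3; ethyl bromoacetate, THF, −78 → 0 °C
Reagents that add atoms: ethyl bromoacetate CCOC(=O)CBr
Why: Birch-type reductive alkylation: axial protonation at C10 gives the trans-fused enolate (H10 anti to the C19 methyl), and the regiodefined enolate is alkylated at C9 from the face opposite the axial C19 methyl, which should set C10 and quaternary C9 (C11 β, C20 α).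

Step 6
Reactants: 12 ethyl 2-[(1R,4aR,8aS)-1,4a,5-trimethyl-2-oxo-1,2,3,4,4a,7,8,8a-octahydronaphthalen-1-yl]acetate
Product: 13 ethyl 2-[(1R,4aR,8aR)-1,4a,5-trimethyl-2-methylidene-1,2,3,4,4a,7,8,8a-octahydronaphthalen-1-yl]acetate
Conditions: Zn, CH2Br2, TiCl4, THF/CH2Cl2, 0 → 23 °C
Reagents that add atoms: dibromomethane BrCBr
Why: Lombardo methylenation is non-basic and selective for the ketone over the ester, so the hindered, enolizable C8 ketone should give the exocyclic alkene without Claisen-type side reactions.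

Step 7
Reactants: 13 ethyl 2-[(1R,4aR,8aR)-1,4a,5-trimethyl-2-methylidene-1,2,3,4,4a,7,8,8a-octahydronaphthalen-1-yl]acetate
Product: 14 2-[(1R,4aR,8aR)-1,4a,5-trimethyl-2-methylidene-1,2,3,4,4a,7,8,8a-octahydronaphthalen-1-yl]ethan-1-ol
Conditions: LiAlH4, Et2O, 0 °C
Reagents that add atoms: none
Why: Hydride reduction of the ester with LiAlH4 gives the primary alcohol and leaves both alkenes untouched.

Step 8
Reactants: 14 2-[(1R,4aR,8aR)-1,4a,5-trimethyl-2-methylidene-1,2,3,4,4a,7,8,8a-octahydronaphthalen-1-yl]ethan-1-ol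
Product: 15 2-[(1S,2R,4aR,8aR)-1,2,4a,5-tetramethyl-1,2,3,4,4a,7,8,8a-octahydronaphthalen-1-yl]ethan-1-ol
Conditions: H2 (1 atm), [Ir(cod)(PCy3)(py)]PF6 (2 mol %), CH2Cl2, 0 → 23 °C
Reagents that add atoms: none
Why: Hydroxyl-directed homogeneous hydrogenation: the C12 hydroxyl on the β-oriented arm should bind iridium and deliver hydrogen to C8 from the β face, anti to the axial C20 methyl, which gives the equatorial α-methyl at C8, while the uncoordinated, hindered trisubstituted C3=C4 bond reacts more slowly.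

Step 9
Reactants: 15 2-[(1S,2R,4aR,8aR)-1,2,4a,5-tetramethyl-1,2,3,4,4a,7,8,8a-octahydronaphthalen-1-yl]ethan-1-ol
Product: 16 (1S,2R,4aR,8aR)-1-(2-iodoethyl)-1,2,4a,5-tetramethyl-1,2,3,4,4a,7,8,8a-octahydronaphthalene
Conditions: I2, PPh3, imidazole, CH2Cl2, 0 °C
Reagents that add atoms: iodine II
Why: Appel iodination converts the primary alcohol into the iodide under neutral conditions that affect neither the alkene nor the stereocentres.

Step 10
Reactants: 17 but-2-yne-1,4-diol
Product: 19 4-[(tert-butyldimethylsilyl)oxy]but-2-yn-1-ol, via sodium alkoxide 18 (not isolated)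
Conditions: NaH (1.0 equiv), THF, 0 °C; then TBSCl (1.0 equiv), 23 °C
Reagents that add atoms: tert-butyldimethylsilyl chloride CC(C)(C)[Si](C)(C)Cl
Why: Williamson-type monosilylation through the sparingly soluble monosodium alkoxide should give mainly the mono-silyl ether of the symmetrical diol.

Step 11
Reactants: 19 4-[(tert-butyldimethylsilyl)oxy]but-2-yn-1-ol
Product: 21 (Z)-4-[(tert-butyldimethylsilyl)oxy]-3-iodobut-2-en-1-ol, via vinylalanate 20 (not isolated)
Conditions: NaAlH2(OCH2CH2OMe)2 (1.6 equiv), THF, 0 → 23 °C; then I2, THF, −78 °C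
Reagents that add atoms: iodine II
Why: Hydroxyl-directed trans-hydroalumination places hydride at C14 and aluminium at C13 in a five-membered alanate, and iodinolysis with retention should give the Z iodide in which the two CH2O groups are trans.

Step 12
Reactants: 16 (1S,2R,4aR,8aR)-1-(2-iodoethyl)-1,2,4a,5-tetramethyl-1,2,3,4,4a,7,8,8a-octahydronaphthalene; 21 (Z)-4-[(tert-butyldimethylsilyl)oxy]-3-iodobut-2-en-1-ol
Product: 24 (E)-3-{[(tert-butyldimethylsilyl)oxy]methyl}-5-[(1S,2R,4aR,8aR)-1,2,4a,5-tetramethyl-1,2,3,4,4a,7,8,8a-octahydronaphthalen-1-yl]pent-2-en-1-ol, via alkyllithium 22 (not isolated), via borate 23 (not isolated)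
Conditions: 16, t-BuLi (2.1 equiv), Et2O, −78 °C; B-methoxy-9-BBN, THF, −78 → 23 °C; then 21, Pd(dppf)Cl2 (5 mol %), AsPh3, K3PO4 (aq), DMF, 23 °C
Reagents that add atoms: none
Why: B-alkyl Suzuki–Miyaura coupling: lithium–iodine exchange and capture by the borinate give an ate complex that transfers the primary alkyl group to palladium, and coupling with the alkenyl iodide proceeds with retention of geometry, so C12 ends cis to C15.

Step 13
Reactants: 24 (E)-3-{[(tert-butyldimethylsilyl)oxy]methyl}-5-[(1S,2R,4aR,8aR)-1,2,4a,5-tetramethyl-1,2,3,4,4a,7,8,8a-octahydronaphthalen-1-yl]pent-2-en-1-ol; 25 docosanoic acid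
Product: 26 (E)-3-{[(tert-butyldimethylsilyl)oxy]methyl}-5-[(1S,2R,4aR,8aR)-1,2,4a,5-tetramethyl-1,2,3,4,4a,7,8,8a-octahydronaphthalen-1-yl]pent-2-en-1-yl docosanoate
Conditions: DCC (1.2 equiv), DMAP (0.1 equiv), CH2Cl2/THF, 23 °C
Reagents that add atoms: none
Why: Steglich esterification acylates the only free hydroxyl group (O15).

Step 14
Reactants: 26 (E)-3-{[(tert-butyldimethylsilyl)oxy]methyl}-5-[(1S,2R,4aR,8aR)-1,2,4a,5-tetramethyl-1,2,3,4,4a,7,8,8a-octahydronaphthalen-1-yl]pent-2-en-1-yl docosanoate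
Product: 27 (E)-3-(hydroxymethyl)-5-[(1S,2R,4aR,8aR)-1,2,4a,5-tetramethyl-1,2,3,4,4a,7,8,8a-octahydronaphthalen-1-yl]pent-2-en-1-yl docosanoate (target)
Conditions: HF·pyridine, THF/pyridine, 0 → 23 °C
Reagents that add atoms: none
Why: Fluoride-mediated desilylation frees O16, and acyl migration is excluded because O15 and O16 are trans across the C13=C14 bond.

**Compound list**
1 | 3-methylpentane-2,4-dione | CC(=O)C(C)C(C)=O | starting material
2 | pent-1-en-3-one | C=CC(=O)CC | starting material
3 | 3-acetyl-3-methyloctane-2,6-dione | CCC(=O)CCC(C)(C(C)=O)C(C)=O | intermediate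
4 | 3-[2-(2-ethyl-1,3-dioxolan-2-yl)ethyl]-3-methylpentane-2,4-dione | CCC1(CCC(C)(C(C)=O)C(C)=O)OCCO1 | intermediate
5 | vinyltriphenylphosphonium bromide | C=C[P+](c1ccccc1)(c1ccccc1)c1ccccc1.[Br-] | starting material
6 | lithium enolate of the pro-S acetyl group of 4 (not isolated) | [Li+].CCC1(OCCO1)CC[C@@](C([O-])=C)(C)C(C)=O | intermediate
7 | phosphonium ylide with the C1–C2 bond formed, C3 ylide carbon (not isolated) | CCC1(OCCO1)CC[C@@](C(=O)CCC=P(c2ccccc2)(c2ccccc2)c2ccccc2)(C)C(C)=O | intermediate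
8 | (S)-2-[2-(2-ethyl-1,3-dioxolan-2-yl)ethyl]-2,3-dimethylcyclohex-3-en-1-one | CCC1(OCCO1)CC[C@@]2(C)C(C)=CCCC2=O | intermediate
9 | (S)-2,3-dimethyl-2-(3-oxopentyl)cyclohex-3-en-1-one (not isolated) | CCC(=O)CC[C@@]1(C)C(C)=CCCC1=O | intermediate
10 | (S)-1,4a,5-trimethyl-4,4a,7,8-tetrahydronaphthalen-2(3H)-one | O=C1CC[C@@]2(C)C(C)=CCCC2=C1C | intermediate
11 | trans-fused lithium enolate (C8 enolate, H10 β, C19 α; not isolated) | [Li+].CC1=C([O-])CC[C@@]2(C)C(C)=CCC[C@H]12 | intermediate
12 | ethyl 2-[(1R,4aR,8aS)-1,4a,5-trimethyl-2-oxo-1,2,3,4,4a,7,8,8a-octahydronaphthalen-1-yl]acetate | CCOC(=O)C[C@@]1(C)C(=O)CC[C@@]2(C)C(C)=CCC[C@H]12 | intermediate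
13 | ethyl 2-[(1R,4aR,8aR)-1,4a,5-trimethyl-2-methylidene-1,2,3,4,4a,7,8,8a-octahydronaphthalen-1-yl]acetate | CCOC(=O)C[C@@]1(C)C(=C)CC[C@@]2(C)C(C)=CCC[C@H]12 | intermediate
14 | 2-[(1R,4aR,8aR)-1,4a,5-trimethyl-2-methylidene-1,2,3,4,4a,7,8,8a-octahydronaphthalen-1-yl]ethan-1-ol | OCC[C@@]1(C)C(=C)CC[C@@]2(C)C(C)=CCC[C@H]12 | intermediate
15 | 2-[(1S,2R,4aR,8aR)-1,2,4a,5-tetramethyl-1,2,3,4,4a,7,8,8a-octahydronaphthalen-1-yl]ethan-1-ol | OCC[C@@]1(C)[C@H](C)CC[C@@]2(C)C(C)=CCC[C@H]12 | intermediate
16 | (1S,2R,4aR,8aR)-1-(2-iodoethyl)-1,2,4a,5-tetramethyl-1,2,3,4,4a,7,8,8a-octahydronaphthalene | ICC[C@@]1(C)[C@H](C)CC[C@@]2(C)C(C)=CCC[C@H]12 | intermediate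
17 | but-2-yne-1,4-diol | OCC#CCO | starting material
18 | monosodium alkoxide of but-2-yne-1,4-diol (not isolated) | [Na+].[O-]CC#CCO | intermediate
19 | 4-[(tert-butyldimethylsilyl)oxy]but-2-yn-1-ol | CC(C)(C)[Si](C)(C)OCC#CCO | intermediate
20 | sodium five-membered alkoxy(vinyl)alanate, Al on C13 (not isolated) | [Na+].COCCO[Al-]1(OCCOC)OCC=C1CO[Si](C)(C)C(C)(C)C | intermediate
21 | (Z)-4-[(tert-butyldimethylsilyl)oxy]-3-iodobut-2-en-1-ol | OC/C=C(/CO[Si](C)(C)C(C)(C)C)I | intermediate
22 | primary alkyllithium from 16 (not isolated) | [Li]CC[C@@]1(C)[C@H](C)CC[C@@]2(C)C(C)=CCC[C@H]12 | intermediate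
23 | lithium B-alkyl-B-methoxy-9-borabicyclo[3.3.1]nonane ate complex (not isolated) | [Li+].CO[B-]1(CC[C@@]2(C)[C@H](C)CC[C@@]3(C)C(C)=CCC[C@H]23)C2CCCC1CCC2 | intermediate
24 | (E)-3-{[(tert-butyldimethylsilyl)oxy]methyl}-5-[(1S,2R,4aR,8aR)-1,2,4a,5-tetramethyl-1,2,3,4,4a,7,8,8a-octahydronaphthalen-1-yl]pent-2-en-1-ol | OC/C=C(/CO[Si](C)(C)C(C)(C)C)CC[C@@]1(C)[C@H](C)CC[C@@]2(C)C(C)=CCC[C@H]12 | intermediate
25 | docosanoic acid | CCCCCCCCCCCCCCCCCCCCCC(=O)O | starting material
26 | (E)-3-{[(tert-butyldimethylsilyl)oxy]methyl}-5-[(1S,2R,4aR,8aR)-1,2,4a,5-tetramethyl-1,2,3,4,4a,7,8,8a-octahydronaphthalen-1-yl]pent-2-en-1-yl docosanoate | CCCCCCCCCCCCCCCCCCCCCC(=O)OC/C=C(/CO[Si](C)(C)C(C)(C)C)CC[C@@]1(C)[C@H](C)CC[C@@]2(C)C(C)=CCC[C@H]12 | intermediate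
27 | (E)-3-(hydroxymethyl)-5-[(1S,2R,4aR,8aR)-1,2,4a,5-tetramethyl-1,2,3,4,4a,7,8,8a-octahydronaphthalen-1-yl]pent-2-en-1-yl docosanoate | CCCCCCCCCCCCCCCCCCCCCC(=O)OC/C=C(/CO)CC[C@@]1(C)[C@H](C)CC[C@@]2(C)C(C)=CCC[C@H]12 | target

**Step count and risks**

Total step count: 14. Longest linear sequence: 12 steps (steps 1–9 and 12–14).

Steps most likely to fail:

1. Step 3 (proposed new method). The risk is insufficient discrimination between the two enantiotopic acetyl groups, or proton exchange between them before the C–C bond forms, either of which would erode the enantiomeric purity of 8. The fallback uses known chemistry, sets out from 4 and comes back at 8. Desymmetrizing reduction of the pro-S acetyl of 4 with an NADPH-dependent ketoreductase (glucose/glucose dehydrogenase recycling, pH 7 buffer, 30 °C) should give (3R,4S)-3-[2-(2-ethyl-1,3-dioxolan-2-yl)ethyl]-4-hydroxy-3-methylpentan-2-one F1. Methylenation of the remaining ketone with Cp2TiMe2 (toluene, 70 °C) should give (2S,3S)-3-[2-(2-ethyl-1,3-dioxolan-2-yl)ethyl]-3,4-dimethylpent-4-en-2-ol F2. Dess–Martin oxidation should give (S)-3-[2-(2-ethyl-1,3-dioxolan-2-yl)ethyl]-3,4-dimethylpent-4-en-2-one F3. Deprotonation of its only enolizable position with LiN(iPr)2 (THF, −78 °C) and allylation with allyl bromide should give (S)-3-[2-(2-ethyl-1,3-dioxolan-2-yl)ethyl]-2,3-dimethylocta-1,7-dien-4-one F4. Ring-closing metathesis of F4 with the second-generation Grubbs catalyst RuCl2(H2IMes)(PCy3)(=CHPh) (CH2Cl2, 40 °C) then forms the same C3=C4 bond and gives 8.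

2. Step 8. The risk is loss of chemoselectivity (hydrogenation of the ring-A C3=C4 bond by the cationic iridium catalyst) or poor facial selectivity at C8. The fallback sets out from 13 and comes back at 15. Hydroboration of the exocyclic alkene of 13 with 9-BBN (THF, 23 °C; the trisubstituted ring alkene and the ester should not react) and oxidation with NaBO3·4H2O should give ethyl 2-[(1R,2R,4aR,8aR)-2-(hydroxymethyl)-1,4a,5-trimethyl-1,2,3,4,4a,7,8,8a-octahydronaphthalen-1-yl]acetate F5, with boron and hydrogen added from the β face, anti to the axial C20 methyl. Mesylation (MsCl, Et3N, CH2Cl2, 0 °C) should give ethyl 2-[(1R,2R,4aR,8aR)-2-(methanesulfonyloxymethyl)-1,4a,5-trimethyl-1,2,3,4,4a,7,8,8a-octahydronaphthalen-1-yl]acetate F6. LiBHEt3 (THF, 65 °C) then reduces the mesylate to the C17 methyl and the ester to the primary alcohol in one operation and gives 15.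

3. Step 12. The risk is incomplete lithium–iodine exchange or protonation of the alkyllithium, and slow boron-to-palladium transfer with competing β-hydride elimination, so that the C12–C13 bond forms in low yield. The fallback sets out from 16 and 21 and comes back at 24. Direct insertion of Zn (LiCl, THF, 40 °C) into the carbon–iodine bond of 16 should give {2-[(1S,2R,4aR,8aR)-1,2,4a,5-tetramethyl-1,2,3,4,4a,7,8,8a-octahydronaphthalen-1-yl]ethyl}zinc iodide F7, used in solution. Compound 21 is converted with TESCl and imidazole into (Z)-4-[(tert-butyldimethylsilyl)oxy]-3-iodobut-2-en-1-yl triethylsilyl ether F8. Negishi coupling of F7 with F8 (Pd(OAc)2, SPhos, THF, 23 °C) should give, with retention of alkene geometry, the triethylsilyl ether of 24 F9. PPTS in MeOH at 0 °C then removes the primary triethylsilyl group in the presence of the tert-butyldimethylsilyl ether and gives 24.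

Further compounds
F1 | step 3 | (3R,4S)-3-[2-(2-ethyl-1,3-dioxolan-2-yl)ethyl]-4-hydroxy-3-methylpentan-2-one | CCC1(OCCO1)CC[C@@]([C@H](C)O)(C)C(C)=O
F2 | step 3 | (2S,3S)-3-[2-(2-ethyl-1,3-dioxolan-2-yl)ethyl]-3,4-dimethylpent-4-en-2-ol | CCC1(OCCO1)CC[C@@]([C@H](C)O)(C)C(C)=C
F3 | step 3 | (S)-3-[2-(2-ethyl-1,3-dioxolan-2-yl)ethyl]-3,4-dimethylpent-4-en-2-one | CCC1(OCCO1)CC[C@@](C(C)=O)(C)C(C)=C
F4 | step 3 | (S)-3-[2-(2-ethyl-1,3-dioxolan-2-yl)ethyl]-2,3-dimethylocta-1,7-dien-4-one | CCC1(OCCO1)CC[C@@](C(=O)CCC=C)(C)C(C)=C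
F5 | step 8 | ethyl 2-[(1R,2R,4aR,8aR)-2-(hydroxymethyl)-1,4a,5-trimethyl-1,2,3,4,4a,7,8,8a-octahydronaphthalen-1-yl]acetate | CCOC(=O)C[C@@]1(C)[C@H](CO)CC[C@@]2(C)C(C)=CCC[C@H]12
F6 | step 8 | ethyl 2-[(1R,2R,4aR,8aR)-2-(methanesulfonyloxymethyl)-1,4a,5-trimethyl-1,2,3,4,4a,7,8,8a-octahydronaphthalen-1-yl]acetate | CCOC(=O)C[C@@]1(C)[C@H](COS(C)(=O)=O)CC[C@@]2(C)C(C)=CCC[C@H]12
F7 | step 12 | {2-[(1S,2R,4aR,8aR)-1,2,4a,5-tetramethyl-1,2,3,4,4a,7,8,8a-octahydronaphthalen-1-yl]ethyl}zinc iodide | I[Zn]CC[C@@]1(C)[C@H](C)CC[C@@]2(C)C(C)=CCC[C@H]12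
F8 | step 12 | (Z)-4-[(tert-butyldimethylsilyl)oxy]-3-iodobut-2-en-1-yl triethylsilyl ether | CC[Si](CC)(CC)OC/C=C(/CO[Si](C)(C)C(C)(C)C)I
F9 | step 12 | triethylsilyl ether of 24 | CC[Si](CC)(CC)OC/C=C(/CO[Si](C)(C)C(C)(C)C)CC[C@@]1(C)[C@H](C)CC[C@@]2(C)C(C)=CCC[C@H]12
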